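**Retrosynthetic overview**
1. The target is the erythro-(7R,8S) 8-O-4′ neolignan. C7 is the benzylic carbinol carbon on ring A (guaiacyl ring), C8 carries the aryl ether oxygen of ring B (acetosyringone ring), and C9 is the CH2OH carbon.
2. The key disconnection is C7–C8, an anti-aldol retron once C9 is raised to the aldehyde level. It leads to 2-(4-acetyl-2,6-dimethoxyphenoxy)acetaldehyde (donor) and O-pivaloyl vanillin (acceptor), joined by a D-proline-catalysed direct cross-aldol that sets both stereocentres in one operation.
3. Enabling feature: C8 is a CH flanked by the ring-B ether oxygen and C9, so the C8–C9 unit is a latent enolisable α-aryloxyacetaldehyde (enamine donor). C7 sits directly on ring A, so it is a latent non-enolisable aryl aldehyde carbon, and the anti O/O pattern at C7/C8 is the native outcome of an (E)-enamine aldol.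
4. No ring is formed. Both benzene rings are bought (acetosyringone, vanillin); the donor comes from O-allylation/ozonolysis and the acceptor from O-pivaloylation, which is an electron-withdrawing, activating mask.
5. End game: chemoselective in-flask NaBH4 reduction of the C9 aldehyde (the aryl ketone needs no protection), then methanolysis of the pivalate.

Key step: step 4

**Route**

Step 1
Reactants: 1 acetosyringone; 2 allyl bromide
Product: 3 1-[3,5-dimethoxy-4-(prop-2-en-1-yloxy)phenyl]ethan-1-one
Conditions: K2CO3, DMF, 50 °C
Reagents that add atoms: none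
Why: Williamson ether synthesis, in which the acetyl-stabilised phenoxide of 1 (the only acidic O–H) displaces bromide from the unhindered allylic halide by SN2, with both ortho positions blocked by methoxy groups so that only O-alkylation is productive.

Step 2
Reactants: 3 1-[3,5-dimethoxy-4-(prop-2-en-1-yloxy)phenyl]ethan-1-one
Product: 5 2-(4-acetyl-2,6-dimethoxyphenoxy)acetaldehyde, via ozonide 4 (not isolated)
Conditions: O3, CH2Cl2, −78 °C (indicator end point); then Me2S, −78 °C → rt
Reagents that add atoms: ozone, [O-][O+]=O
Why: Ozonolysis (Criegee mechanism) of the isolated terminal alkene, which should react far faster than the acetyl-deactivated arene, gives ozonide 4, and dimethyl sulfide reduces it to the aldehyde without over-oxidation; no stereocentre is created.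

Step 3
Reactants: 6 vanillin
Product: 7 4-formyl-2-methoxyphenyl pivalate
Conditions: PivCl, Et3N, DMAP (cat.), CH2Cl2, 0 °C → rt
Reagents that add atoms: pivaloyl chloride, CC(C)(C)C(Cl)=O
Why: DMAP-catalysed O-acylation of the phenol; the pivalate is chosen because it is electron-withdrawing (it raises the electrophilicity of the formyl group for step 4) yet too hindered to acylate the amine catalyst.

Step 4
Reactants: 5 2-(4-acetyl-2,6-dimethoxyphenoxy)acetaldehyde; 7 4-formyl-2-methoxyphenyl pivalate
Product: 10 4-[(1R,2S)-2-(4-acetyl-2,6-dimethoxyphenoxy)-1,3-dihydroxypropyl]-2-methoxyphenyl pivalate, via enamine 8 (not isolated), via aldol aldehyde 9 (not isolated)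
Conditions: D-proline (20 mol%), DMF, 4 °C, 5 added slowly (syringe pump) to 7 (2.5 equiv); then MeOH, NaBH4, −40 °C
Reagents that add atoms: none
Why: D-proline condenses only with the enolisable aldehyde 5 to give (E)-enamine 8, whose nucleophilic carbon (future C8) adds to the formyl carbon of 7 (future C7) in a chair-like transition state in which the catalyst's carboxylic acid hydrogen-bonds to the aldehyde oxygen, and hydrolysis then releases anti-aldol 9 and the catalyst. The closest known reaction type is the proline-catalysed direct anti-selective cross-aldol between two aldehydes, which covers α-oxygenated aldehyde donors and aryl aldehyde acceptors. No ring is closed. C7 (R) should result from Si-face attack on the aldehyde, enforced by the CO2H···O=C hydrogen bond of the (R)-configured catalyst with the aryl group pseudo-equatorial; C8 (S in 10) should result from the (E)-enamine geometry and attack on the enamine face syn to the carboxylic acid, and together these give the anti (erythro) relationship. The step needs cross- over homo-aldol selectivity and a clean donor/acceptor assignment, which are secured because 7 has no α-hydrogen and is activated by the pivalate, 5 is kept at low concentration by slow addition into excess 7, and the aryl methyl ketone of ring B neither forms an enamine nor acts as acceptor under these conditions. NaBH4 at −40 °C then reduces the C9 aldehyde before it can epimerise or undergo retro-aldol cleavage and should leave the deactivated aryl ketone and the pivalate untouched.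

Step 5
Reactants: 10 4-[(1R,2S)-2-(4-acetyl-2,6-dimethoxyphenoxy)-1,3-dihydroxypropyl]-2-methoxyphenyl pivalate
Product: 11 1-(4-{[(1R,2S)-1,3-dihydroxy-1-(4-hydroxy-3-methoxyphenyl)propan-2-yl]oxy}-3,5-dimethoxyphenyl)ethan-1-one (target)
Conditions: K2CO3, MeOH, 0 °C → rt; aq. NH4Cl
Reagents that add atoms: none
Why: Base-mediated transesterification (methanolysis) of the aryl pivalate, an activated ester because the phenoxide is a good leaving group, while the two alcohols, the aryl ketone and both stereocentres (neither is α to a carbonyl) should be inert to K2CO3/MeOH at room temperature.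

**Compound list**
1 | acetosyringone, 1-(4-hydroxy-3,5-dimethoxyphenyl)ethan-1-one | CC(=O)c1cc(OC)c(O)c(OC)c1 | starting material
2 | allyl bromide, 3-bromoprop-1-ene | C=CCBr | starting material
3 | 1-[3,5-dimethoxy-4-(prop-2-en-1-yloxy)phenyl]ethan-1-one | CC(=O)c1cc(OC)c(OCC=C)c(OC)c1 | intermediate
4 | 1-[3,5-dimethoxy-4-(1,2,4-trioxolan-3-ylmethoxy)phenyl]ethan-1-one (secondary ozonide, racemic at the ring carbon) | CC(=O)c1cc(OC)c(OCC2OCOO2)c(OC)c1 | intermediate (not isolated)
5 | 2-(4-acetyl-2,6-dimethoxyphenoxy)acetaldehyde | CC(=O)c1cc(OC)c(OCC=O)c(OC)c1 | intermediate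
6 | vanillin, 4-hydroxy-3-methoxybenzaldehyde | COc1cc(C=O)ccc1O | starting material
7 | 4-formyl-2-methoxyphenyl pivalate (2,2-dimethylpropanoate) | COc1cc(C=O)ccc1OC(=O)C(C)(C)C | intermediate
8 | (2R)-1-[(E)-2-(4-acetyl-2,6-dimethoxyphenoxy)ethenyl]pyrrolidine-2-carboxylic acid (enamine of 5 with D-proline) | CC(=O)c1cc(OC)c(O/C=C/N2CCC[C@@H]2C(O)=O)c(OC)c1 | intermediate (not isolated)
9 | 4-[(1R,2R)-2-(4-acetyl-2,6-dimethoxyphenoxy)-1-hydroxy-3-oxopropyl]-2-methoxyphenyl pivalate (anti-aldol aldehyde) | COc1cc([C@@H](O)[C@H](C=O)Oc2c(OC)cc(C(C)=O)cc2OC)ccc1OC(=O)C(C)(C)C | intermediate (not isolated)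
10 | 4-[(1R,2S)-2-(4-acetyl-2,6-dimethoxyphenoxy)-1,3-dihydroxypropyl]-2-methoxyphenyl pivalate | COc1cc([C@@H](O)[C@H](CO)Oc2c(OC)cc(C(C)=O)cc2OC)ccc1OC(=O)C(C)(C)C | intermediate
11 | 1-(4-{[(1R,2S)-1,3-dihydroxy-1-(4-hydroxy-3-methoxyphenyl)propan-2-yl]oxy}-3,5-dimethoxyphenyl)ethan-1-one | COc1cc([C@@H](O)[C@H](CO)Oc2c(OC)cc(C(C)=O)cc2OC)ccc1O | target

**Step count**
Total step count: 5. Longest linear sequence: 4 steps (steps 1, 2, 4, 5).

**Steps most likely to fail**

Step 4 (key step). Self-aldolisation of the very electrophilic donor 5 may outrun addition to the only moderately electrophilic aryl aldehyde 7, and the anti selectivity may erode by retro-aldol equilibration before the reduction; the minor threo isomer would have to be removed at the stage of 10. The fallback sets out from 3 and 7 and comes back to the route at 9. It replaces the catalytic enamine by a preformed (E)-γ-aryloxyallylboron nucleophile that tolerates the aryl ketone. Cross-metathesis of 3 with vinylboronic acid pinacol ester (second-generation ruthenium benzylidene catalyst, CH2Cl2, 40 °C) would give the (E)-alkenylboronate F1. Iridium-catalysed double-bond transposition ([Ir(cod)(PPh2Me)2]PF6 activated with H2, THF) would move the alkene into conjugation with the ether oxygen and give the (E)-γ-aryloxyallylboronate F2. Chiral phosphoric acid-catalysed allylboration of 7 (toluene, −30 °C, with (S)-TRIP, taken to be the enantiomer that sends the allyl unit to the Si face of the aldehyde; this sense must be confirmed before committing) should pass through a closed chair transition state in which the E geometry becomes the anti relationship. It would give the pinacol borate F3 and, after aqueous work-up, the anti-homoallylic alcohol F4. Ozonolysis (O3, CH2Cl2, −78 °C; then Me2S) through the ozonide F5 would deliver aldol aldehyde 9, which is reduced with NaBH4 as in step 4 to 10.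

Step 2. Ozone may attack the trialkoxyarene or over-oxidise the aldehyde, and 5 may hydrate or oligomerise during isolation. The fallback sets out from 1 and comes back at 5 and uses no oxidant. Alkylation of 1 with bromoacetaldehyde diethyl acetal (K2CO3, KI cat., DMF, 110 °C) would give the diethyl acetal F6, which is stable on storage, and mild acid hydrolysis (2 M HCl, THF, 40 °C) would release 5 immediately before the aldol.

Step 5. Methanolysis of the hindered pivalate may be slow, and prolonged exposure to base may cause acyl transfer to the C9/C7 hydroxyls or degradation of the p-hydroxybenzyl alcohol. The fallback sets out from 6 and comes back at 11 and uses a more labile phenol mask. Acetylation of 6 (Ac2O, pyridine) would give vanillin acetate F7. The same D-proline cross-aldol with 5, run with a higher catalyst loading to allow for some N-acetylation of the catalyst, would give the aldol aldehyde F8, which is reduced in the flask (NaBH4, MeOH, −40 °C) to the diol acetate F9. The phenolic acetate would then be removed under neutral conditions (NH4OAc, MeOH/H2O, rt) to give 11; any acetate already lost during the reduction leads to the same product.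

**Further compounds**
F1 | step 4 | 1-[3,5-dimethoxy-4-{[(2E)-3-(4,4,5,5-tetramethyl-1,3,2-dioxaborolan-2-yl)prop-2-en-1-yl]oxy}phenyl]ethan-1-one | CC(=O)c1cc(OC)c(OC/C=C/B2OC(C)(C)C(C)(C)O2)c(OC)c1
F2 | step 4 | 1-[3,5-dimethoxy-4-{[(1E)-3-(4,4,5,5-tetramethyl-1,3,2-dioxaborolan-2-yl)prop-1-en-1-yl]oxy}phenyl]ethan-1-one | CC(=O)c1cc(OC)c(O/C=C/CB2OC(C)(C)C(C)(C)O2)c(OC)c1
F3 | step 4 | 4-[(1R,2S)-2-(4-acetyl-2,6-dimethoxyphenoxy)-1-[(4,4,5,5-tetramethyl-1,3,2-dioxaborolan-2-yl)oxy]but-3-en-1-yl]-2-methoxyphenyl pivalate | COc1cc([C@@H](OB2OC(C)(C)C(C)(C)O2)[C@H](C=C)Oc2c(OC)cc(C(C)=O)cc2OC)ccc1OC(=O)C(C)(C)C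
F4 | step 4 | 4-[(1R,2S)-2-(4-acetyl-2,6-dimethoxyphenoxy)-1-hydroxybut-3-en-1-yl]-2-methoxyphenyl pivalate | COc1cc([C@@H](O)[C@H](C=C)Oc2c(OC)cc(C(C)=O)cc2OC)ccc1OC(=O)C(C)(C)C
F5 | step 4 | 4-[(1R,2R)-2-(4-acetyl-2,6-dimethoxyphenoxy)-1-hydroxy-2-(1,2,4-trioxolan-3-yl)ethyl]-2-methoxyphenyl pivalate | COc1cc([C@@H](O)[C@H](C2OCOO2)Oc2c(OC)cc(C(C)=O)cc2OC)ccc1OC(=O)C(C)(C)C
F6 | step 2 | 1-[4-(2,2-diethoxyethoxy)-3,5-dimethoxyphenyl]ethan-1-one | CCOC(COc1c(OC)cc(C(C)=O)cc1OC)OCC
F7 | step 5 | 4-formyl-2-methoxyphenyl acetate | COc1cc(C=O)ccc1OC(C)=O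
F8 | step 5 | 4-[(1R,2R)-2-(4-acetyl-2,6-dimethoxyphenoxy)-1-hydroxy-3-oxopropyl]-2-methoxyphenyl acetate | COc1cc([C@@H](O)[C@H](C=O)Oc2c(OC)cc(C(C)=O)cc2OC)ccc1OC(C)=O
F9 | step 5 | 4-[(1R,2S)-2-(4-acetyl-2,6-dimethoxyphenoxy)-1,3-dihydroxypropyl]-2-methoxyphenyl acetate | COc1cc([C@@H](O)[C@H](CO)Oc2c(OC)cc(C(C)=O)cc2OC)ccc1OC(C)=O
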